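**Plan**

- Retrosynthetic cuts, in order: the coumarin C4–O–CH2 ether bond; the side-chain bond between the olefinic carbon C3' and C4'; the ring bond C1–C2 of the 7-oxabicyclo[2.2.1]heptane; the C=C bond of an allylsilane; the bond between carbinol carbon C4 and gem-dimethyl carbon C3.
- Enabling feature: bridgehead C1 (bonded to O7, CH3, C2 and C6) is a ketal-level carbon, so it can be the cationic carbon of an oxolan-2-ylium ion (ring O7–C1–C6–C5–C4). C2 lies two atoms from C4 across C3, so an allylsilane whose γ-carbon is C2 closes the carbocycle C1–C6 onto that cation and completes the bicycle in one bond.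
- Forward order: oxolanone ring (step 1), allylsilane (step 2), ketal (step 3), carbocycle and bicycle with a vinyl handle (step 4), hydroboration and B-alkyl Suzuki–Miyaura coupling to the E-enoate (step 6), allylic alcohol (step 7), Mitsunobu etherification (step 9).
- Stereochemistry: C4 by reagent control in a Brown reverse prenylation; C1 follows geometrically from C4 and C2 from the exo transition state of step 4; the E-olefin comes from a geometrically defined enol triflate coupled with retention.

Key step: step 4

Remark: locants C1–C6 and O7 are those of the target's 7-oxabicyclo[2.2.1]heptane (C1 methyl-bearing bridgehead, C2 side-chain carbon, C3 CMe2, C4 bridgehead CH); (+)-Ipc2BH is the diisopinocampheylborane made from (−)-α-pinene and BH3·SMe2 and is treated as a stock reagent; ketal 6 is carried as both epimers at the ketal carbon, which becomes trigonal in step 4.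

**Step 1**
Reactants: 1 methyl 4-oxobutanoate
Product: 3 (5S)-5-(2-methylbut-3-en-2-yl)oxolan-2-one, via hydroxy ester 2 (not isolated)
Conditions: (+)-Ipc2BH, 3-methylbuta-1,2-diene, THF, −25 °C; 1, −78 °C; HOCH2CH2NH2, rt; then pTsOH (cat.), CH2Cl2, rt
Reagents that add atoms: 3-methylbuta-1,2-diene, CC(C)=C=C (hydroborated in the flask to the B-prenylborane that transfers the five-carbon unit)
Why: Brown asymmetric allylboration (reverse prenylation), in which the B-prenylborane adds through its γ-carbon in a closed Zimmerman–Traxler chair to the aldehyde only, the isopinocampheyl groups from (−)-α-pinene directing attack to the Re face so that the S carbinol centre forms next to the new quaternary carbon, and the γ-hydroxy ester released by ethanolamine lactonizes under acid.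

**Step 2**
Reactants: 3 (5S)-5-(2-methylbut-3-en-2-yl)oxolan-2-one
Product: 4 (5S)-5-[(3E)-2-methyl-5-(trimethylsilyl)pent-3-en-2-yl]oxolan-2-one
Conditions: allyltrimethylsilane (4 equiv), second-generation Hoveyda–Grubbs catalyst (5 mol %), CH2Cl2, 40 °C
Reagents that add atoms: allyltrimethylsilane, C=CC[Si](C)(C)C
Why: olefin cross-metathesis, in which the vinyl group on a quaternary carbon cannot homodimerize and is therefore taken to the cross product by the alkylidene of the excess, fast-reacting allylsilane, the tert-alkyl substituent enforcing E geometry and the stereocentre remaining untouched.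

**Step 3**
Reactants: 4 (5S)-5-[(3E)-2-methyl-5-(trimethylsilyl)pent-3-en-2-yl]oxolan-2-one
Product: 6 (5S)-2-methoxy-2-methyl-5-[(3E)-2-methyl-5-(trimethylsilyl)pent-3-en-2-yl]oxolane (both C2 epimers), via lactol 5 (not isolated)
Conditions: MeLi (1.05 equiv), THF, −78 °C; AcOH; then MeOH, PPTS (cat.), 4 Å molecular sieves, rt
Reagents that add atoms: methyllithium, [Li]C; methanol, CO
Why: mono-addition of MeLi to a γ-lactone should stop at the tetrahedral lithium alkoxide at −78 °C and give the lactol on quench, which undergoes Fischer-type ketalization to the five-membered cyclic methyl ketal under an acid too weak to protodesilylate the allylsilane.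

**Step 4**
Reactants: 6 (5S)-2-methoxy-2-methyl-5-[(3E)-2-methyl-5-(trimethylsilyl)pent-3-en-2-yl]oxolane
Product: 8 (1R,2S,4S)-2-ethenyl-1,3,3-trimethyl-7-oxabicyclo[2.2.1]heptane, via oxocarbenium triflate 7 (not isolated)
Conditions: TMSOTf (20 mol %), 2,6-di-tert-butyl-4-methylpyridine (5 mol %), CH2Cl2, −78 → −20 °C; Et3N
Reagents that add atoms: none
Why: TMSOTf ionizes the ketal to the oxolan-2-ylium ion 7, whose cationic carbon (future C1) is attacked by the γ-carbon of the allylsilane (future C2) held over it by the gem-dimethyl tether, and the β-silyl cation then loses the silyl group to the departing methoxy group, leaving the vinyl group and regenerating TMSOTf. The closest known reaction types are the TMSOTf-catalysed Hosomi–Sakurai allylation of acetals and intramolecular allylsilane/oxocarbenium (silyl-Prins) cyclizations that give bridged bicyclic ethers, with the π-route to norbornyl cations as the carbocyclic analogue of closure across positions 1 and 3 of a five-membered ring. The carbocycle C1–C6 closes in the 6-exo-trig mode with respect to the alkene, the C=O+ bond lying outside the new ring, and because this ring spans the two α-carbons of the oxolane the same bond completes the bicyclo[2.2.1] skeleton. C1 is fixed by C4, since the two-atom tether can reach only the face of the cation on which it stands, and C2 is set by the orientation of the alkene: the synclinal arrangement that places the silylmethyl-bearing alkene carbon over O7 (exo) is expected to be preferred to the one that forces it under the C5–C6 ethano bridge (endo), which gives the 2S centre. The step needs γ- over α-attack of the allylsilane and cyclization over protodesilylation; the β-silicon effect should secure the first, and the Thorpe–Ingold effect of C3 together with the buffered, catalytic Lewis acid the second.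

**Step 5**
Reactants: 9 ethyl 3-oxobutanoate
Product: 10 ethyl (2E)-3-{[(trifluoromethyl)sulfonyl]oxy}but-2-enoate
Conditions: Tf2O, aq Me4NOH, hexanes, 5 °C
Reagents that add atoms: trifluoromethanesulfonic anhydride, O=S(=O)(OS(=O)(=O)C(F)(F)F)C(F)(F)F
Why: O-triflation of the β-keto ester enolate, which with the non-chelating tetramethylammonium counter-ion should react from the dipole-minimized geometry and give the E enol triflate (a chelating lithium counter-ion would give Z).

**Step 6**
Reactants: 8 (1R,2S,4S)-2-ethenyl-1,3,3-trimethyl-7-oxabicyclo[2.2.1]heptane; 10 ethyl (2E)-3-{[(trifluoromethyl)sulfonyl]oxy}but-2-enoate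
Product: 12 ethyl (2E)-3-methyl-5-[(1R,2S,4S)-1,3,3-trimethyl-7-oxabicyclo[2.2.1]heptan-2-yl]pent-2-enoate, via alkylborane 11 (not isolated)
Conditions: 9-BBN-H, THF, 0 °C → rt; then 10, Pd(dppf)Cl2 (5 mol %), 3 M aq K3PO4, DMF, rt
Reagents that add atoms: none
Why: anti-Markovnikov hydroboration of the terminal vinyl group followed by B-alkyl Suzuki–Miyaura coupling, in which oxidative addition of the activated enol triflate, transmetalation of the base-activated primary alkylborane and reductive elimination should proceed with retention of the E geometry.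

**Step 7**
Reactants: 12 ethyl (2E)-3-methyl-5-[(1R,2S,4S)-1,3,3-trimethyl-7-oxabicyclo[2.2.1]heptan-2-yl]pent-2-enoate
Product: 13 (2E)-3-methyl-5-[(1R,2S,4S)-1,3,3-trimethyl-7-oxabicyclo[2.2.1]heptan-2-yl]pent-2-en-1-ol
Conditions: iBu2AlH (2.2 equiv), CH2Cl2, −78 °C; aq potassium sodium tartrate
Reagents that add atoms: none
Why: 1,2-reduction of the α,β-unsaturated ester to the allylic alcohol by the aluminium hydride at low temperature, which leaves the trisubstituted alkene and the bridged ether untouched.

**Step 8**
Reactants: 14 1-(2-hydroxy-6-methylphenyl)ethan-1-one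
Product: 15 4-hydroxy-5-methyl-2H-chromen-2-one
Conditions: NaH, (EtO)2CO, toluene, 110 °C; aq HCl
Reagents that add atoms: diethyl carbonate, CCOC(=O)OCC
Why: Claisen-type C-acylation of the ketone enolate by diethyl carbonate followed by lactonization onto the phenoxide (the standard 4-hydroxycoumarin synthesis), the methyl group ortho to the acetyl group fixing the 5-methyl pattern.

**Step 9**
Reactants: 13 (2E)-3-methyl-5-[(1R,2S,4S)-1,3,3-trimethyl-7-oxabicyclo[2.2.1]heptan-2-yl]pent-2-en-1-ol; 15 4-hydroxy-5-methyl-2H-chromen-2-one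
Product: 16 5-methyl-4-{[(2E)-3-methyl-5-[(1R,2S,4S)-1,3,3-trimethyl-7-oxabicyclo[2.2.1]heptan-2-yl]pent-2-en-1-yl]oxy}-2H-chromen-2-one
Conditions: PPh3, DIAD, THF, 0 °C → rt
Reagents that add atoms: none
Why: Mitsunobu etherification, in which the acidic 4-hydroxycoumarin (a vinylogous carboxylic acid) protonates the betaine and its oxygen displaces the alkoxyphosphonium of the primary allylic alcohol by SN2, with no stereocentre involved and the E-alkene retained.

**Compound list**

1 | methyl 4-oxobutanoate | COC(=O)CCC=O | starting material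
2 | methyl (4S)-4-hydroxy-5,5-dimethylhept-6-enoate | COC(=O)CC[C@H](O)C(C)(C)C=C | intermediate
3 | (5S)-5-(2-methylbut-3-en-2-yl)oxolan-2-one | C=CC(C)(C)[C@@H]1CCC(=O)O1 | intermediate
4 | (5S)-5-[(3E)-2-methyl-5-(trimethylsilyl)pent-3-en-2-yl]oxolan-2-one | C[Si](C)(C)C/C=C/C(C)(C)[C@@H]1CCC(=O)O1 | intermediate
5 | (5S)-2-methyl-5-[(3E)-2-methyl-5-(trimethylsilyl)pent-3-en-2-yl]oxolan-2-ol (lactol, in equilibrium with the open hydroxy ketone) | C[Si](C)(C)C/C=C/C(C)(C)[C@@H]1CCC(C)(O)O1 | intermediate
6 | (5S)-2-methoxy-2-methyl-5-[(3E)-2-methyl-5-(trimethylsilyl)pent-3-en-2-yl]oxolane (both C2 epimers) | C[Si](C)(C)C/C=C/C(C)(C)[C@@H]1CCC(C)(OC)O1 | intermediate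
7 | (5S)-2-methyl-5-[(3E)-2-methyl-5-(trimethylsilyl)pent-3-en-2-yl]-4,5-dihydro-3H-furan-1-ium trifluoromethanesulfonate (oxocarbenium ion) | C[Si](C)(C)C/C=C/C(C)(C)[C@@H]1CCC(C)=[O+]1.[O-]S(=O)(=O)C(F)(F)F | intermediate
8 | (1R,2S,4S)-2-ethenyl-1,3,3-trimethyl-7-oxabicyclo[2.2.1]heptane (vinyl group exo, syn to O7) | C=C[C@H]1C(C)(C)[C@@H]2CC[C@@]1(C)O2 | intermediate
9 | ethyl 3-oxobutanoate | CCOC(=O)CC(C)=O | starting material
10 | ethyl (2E)-3-{[(trifluoromethyl)sulfonyl]oxy}but-2-enoate | CCOC(=O)/C=C(\C)OS(=O)(=O)C(F)(F)F | intermediate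
11 | 9-{2-[(1R,2S,4S)-1,3,3-trimethyl-7-oxabicyclo[2.2.1]heptan-2-yl]ethyl}-9-borabicyclo[3.3.1]nonane | C1CCC2CCCC1B2CC[C@H]1C(C)(C)[C@@H]2CC[C@@]1(C)O2 | intermediate
12 | ethyl (2E)-3-methyl-5-[(1R,2S,4S)-1,3,3-trimethyl-7-oxabicyclo[2.2.1]heptan-2-yl]pent-2-enoate | CCOC(=O)/C=C(\C)CC[C@H]1C(C)(C)[C@@H]2CC[C@@]1(C)O2 | intermediate
13 | (2E)-3-methyl-5-[(1R,2S,4S)-1,3,3-trimethyl-7-oxabicyclo[2.2.1]heptan-2-yl]pent-2-en-1-ol | OC/C=C(\C)CC[C@H]1C(C)(C)[C@@H]2CC[C@@]1(C)O2 | intermediate
14 | 1-(2-hydroxy-6-methylphenyl)ethan-1-one | CC(=O)c1c(C)cccc1O | starting material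
15 | 4-hydroxy-5-methyl-2H-chromen-2-one | Cc1cccc2oc(=O)cc(O)c12 | intermediate
16 | 5-methyl-4-{[(2E)-3-methyl-5-[(1R,2S,4S)-1,3,3-trimethyl-7-oxabicyclo[2.2.1]heptan-2-yl]pent-2-en-1-yl]oxy}-2H-chromen-2-one | C/C(=C\COc1cc(=O)oc2cccc(C)c12)CC[C@H]1C(C)(C)[C@@H]2CC[C@@]1(C)O2 | target

**Step count**

Total steps: 9. Longest linear sequence: 7 steps (steps 1, 2, 3, 4, 6, 7, 9).

**Steps most likely to fail**

1. Step 4. The strained bridged transition state may be reached too slowly, so that protodesilylation of the allylsilane or proton loss from the oxocarbenium ion takes over, and the exo/endo facial selectivity at C2 may be poor. Fallback, from 5 to 8: lactol 5 is isolated after the MeLi addition and its open hydroxy ketone form is trapped with TESCl and imidazole as (5S,7E)-6,6-dimethyl-5-[(triethylsilyl)oxy]-9-(trimethylsilyl)non-7-en-2-one F1. TiCl4 in CH2Cl2 at −78 °C should then close only the unstrained cyclohexane by Sakurai addition of the allylsilane to the ketone, through a chair with the silyloxy and alkenyl groups equatorial and therefore cis, giving (2S,4S)-2-ethenyl-1,3,3-trimethyl-4-[(triethylsilyl)oxy]cyclohexan-1-ol F2 as either C1 epimer. pTsOH·H2O in wet CH2Cl2 should remove the silyl group and ionize the tertiary carbinol, and the secondary hydroxyl should capture the cation across the ring to give 8, as in acid-mediated 1,4-cineole formation.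

2. Step 2. Productive metathesis at the neopentyl-type vinyl group may be slow, while self-metathesis of the allylsilane consumes partner and catalyst. Fallback, from 3 to 4: ozonolysis (O3, CH2Cl2, −78 °C; Me2S) should give 2-methyl-2-[(2S)-5-oxooxolan-2-yl]propanal F3. Takai iodo-olefination (CHI3, CrCl2, THF) should give (5S)-5-[(3E)-4-iodo-2-methylbut-3-en-2-yl]oxolan-2-one F4. Negishi coupling with Me3SiCH2ZnCl and Pd(PPh3)4 in THF should then return the E-allylsilane 4.

3. Step 9. The ambident coumarin may be alkylated at C3 or at the lactone carbonyl oxygen, and the allylic alcohol may react by SN2' attack. Fallback, from 15 (with 13) to 16: the polarity is reversed by converting 15 with POCl3 (benzyltriethylammonium chloride, MeCN, reflux) into 4-chloro-5-methyl-2H-chromen-2-one F5. The sodium alkoxide of 13 (NaH, THF, 0 °C) should displace chloride by conjugate addition–elimination at C4, which can give only the 4-O-ether 16.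

**Further compounds**

F1 | step 4 | (5S,7E)-6,6-dimethyl-5-[(triethylsilyl)oxy]-9-(trimethylsilyl)non-7-en-2-one | CC(=O)CC[C@H](O[Si](CC)(CC)CC)C(C)(C)/C=C/C[Si](C)(C)C
F2 | step 4 | (2S,4S)-2-ethenyl-1,3,3-trimethyl-4-[(triethylsilyl)oxy]cyclohexan-1-ol (either C1 epimer) | C=C[C@H]1C(C)(C)[C@@H](O[Si](CC)(CC)CC)CCC1(C)O
F3 | step 2 | 2-methyl-2-[(2S)-5-oxooxolan-2-yl]propanal | O=CC(C)(C)[C@@H]1CCC(=O)O1
F4 | step 2 | (5S)-5-[(3E)-4-iodo-2-methylbut-3-en-2-yl]oxolan-2-one | I/C=C/C(C)(C)[C@@H]1CCC(=O)O1
F5 | step 9 | 4-chloro-5-methyl-2H-chromen-2-one | Cc1cccc2oc(=O)cc(Cl)c12
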